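The ring in this flask I follow by rates alone, without concentrations, from readings of this same flask up to 80.0 min.

| setting | spring | flask |
|---|---|---|
| solid substrate | 0.020 M | 0.020 M |
| remark | the very flask that is asked about, followed so far |  |
| time |  | 4.0 h |

- spring (time / min: ring / %, starting material / %, solid substrate / %): 6.00: 2.7, 4.7, 93.7; 8.00: 3.0, 4.5, 91.9; 12.0: 6.0, 5.6, 87.6; 20.0: 13.1, 6.3, 80.1; 30.0: 22.6, 6.0, 70.0; 50.0: 40.3, 6.8, 50.5; 80.0: 66.3, 6.7, 21.3

(scatter of a reading: 0.3 percentage points)

- solid, in amounts per volume of the solution: solid substrate
- at the start none of the solid substrate is in solution
- starting material is what solid substrate becomes in solution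
- starting material means what is dissolved; the solid is not counted in it

* how much ring there is at 4.0 h, in percent of the solid substrate charged
* concentration of starting material in solution at 4.0 h, in percent of saturation

At the start the solid substrate leaves at 0.210 mM min⁻¹, so my first answer is that the charge is through in 95.2 min. But from 6.00 min to 80.0 min it leaves at 0.196 mM min⁻¹, which I call the crawl, the solid substrate entering solution per minute and per litre. That is a slowing by the factor 0.932, and going round once more gives 102 min, shorter than 4.0 h.

I treat the crawl as the rate-limiting step, because [starting material] stands at 6.7% of the charge, less than the 59 percentage points that passed through it after 20.0 min. From 6.00 min to 80.0 min, the stretch of the crawl itself, ring takes the factor 87.8% of the crawl. The slowing lowers the rate but stretches the time, so it cancels in their product, and I commit to about 87.8% of ring, assuming that ring stays. I also expect [starting material] near zero, since its half-life of 5.40 min is shorter than the 138 min that follow.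

The forecast differs on ring: it gives 70% of ring and 0% of saturation, reading the growing gap in the balance as “suggesting ring is being lost”.

This flask gives 93.1% of ring and 0% of saturation.

    solid substrate ⇌ starting material, rate k1*(cs1 - [starting material]) while solid is left; crystals form when [starting material] > cs1 (solubility = 8.20 mM, k = 0.0280 min⁻¹)
    starting material → ring (k = 0.140 min⁻¹)
    2 starting material → open dimer (k = 4.30 M⁻¹ min⁻¹)

Ring stands at 92.6% after 2.00 h and at 93.1% after 4.00 h, beside 6.90% of open dimer. The neighbour charged with 0.080 M of solid substrate gets the same reckoning: at the same crawl its solid needs 6.80 h, longer than 4.0 h, so by then 58.8% of its charge has left, and the share turns that into 51.6% of ring. That neighbour gives 52.6%, with 43% of its charge still there, solid or dissolved.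

Readings and results come from a simulation on assumed constants; noise was put on by code.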